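Amounts first: three closed-flask runs at different charges of G were known, and I had to say how much L two tanks and one closed flask give at one common charge.

| flask | G | remark | time |
|---|---|---|---|
| Thursday's | 0.66 M | run made earlier |  |
| Monday's | 0.44 M | run made earlier |  |
| Saturday's | 0.99 M | run made earlier |  |
| spring | 0.66 M | one stirred flow tank at steady state, fed with the mixture as stated, mean residence time 6.0 min |  |
| dusk | 0.66 M | a single well-mixed tank run continuously and read at steady state, 18.0 min in it on average |  |
| winter | 0.66 M | a closed flask charged with all of it at once and left for 6.0 min | 6.0 min |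

| run | time / min | L / % | G / % |
|---|---|---|---|
| Thursday's | 0.500 | 40.8 | 9.6 |
| Thursday's | 0.833 | 45.9 | 3.7 |
| Thursday's | 1.33 | 47.9 | 1.4 |
| Thursday's | 2.00 | 49.0 | 1.0 |
| Thursday's | 4.00 | 52.1 | 0.4 |
| Thursday's | 6.00 | 53.8 | 0.4 |
| Monday's | 0.417 | 43.5 | 16.4 |
| Monday's | 0.667 | 49.7 | 6.8 |
| Monday's | 1.00 | 54.2 | 3.2 |
| Monday's | 2.00 | 57.7 | 0.7 |
| Monday's | 3.00 | 59.0 | 0.4 |
| Monday's | 5.00 | 61.9 | 0.4 |
| Saturday's | 0.833 | 37.7 | 2.8 |
| Saturday's | 1.50 | 40.1 | 1.0 |
| Saturday's | 2.50 | 42.2 | 0.5 |
| Saturday's | 3.00 | 42.1 | 0.1 |
| Saturday's | 4.00 | 42.7 | 0.3 |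
| Saturday's | 5.00 | 43.3 | 0.1 |

(each reading ± 0.3 percentage points)

- the stated concentrations are those of everything mixed, before any reaction; amounts are the same in each set-up
- the earlier runs were made in a closed, stirred flask

1. the set-up with the highest amount of L at the outlet or at the end, in percent of the G put in ("none" if the first two lie within 2 percentage points) (spring / dusk / winter / none)
2. amount of L at the outlet or at the end, in percent of the G put in, spring
3. amount of L at the outlet or at the end, in percent of the G put in, dusk
4. amount of L at the outlet or at the end, in percent of the G put in, winter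

Does the charge change what is lost? At each last reading I took the G unseen (neither L nor G) per L, an inverse selectivity I call the loss ratio. Divided by the charge it gave 1.29 M⁻¹ on Thursday's run, 1.38 M⁻¹ on Monday's and 1.32 M⁻¹ on Saturday's, with a mean of 1.33 M⁻¹, the loss number. Winter repeats Thursday's charge and last time, so I expected 53.8 %.

What does a tank do to that ratio? I replaced the falling curve by its mean, half the charge, so the ratio per molar of mean [G] is twice the loss number. Monday's first reading, with the same mean, gave a rough ring constant of 1.79 min⁻¹. That put G near 9.30 % in spring and 3.10 % at dusk. The ratios became 0.163 and 0.0545, and L became 78.0 % and 91.9 %, with dusk ahead.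

But at the last readings [L] rose with the charge, from 0.272 M on Monday's run to 0.429 M on Saturday's, as the starting [G] did, so the loss number did not tell me whether lost G met G or L. I kept both tank figures with a warning: they leave [L] out, so a loss by G meeting L could make them too high.

The forecast said dusk, with 84 %, 94.5 % and 54 %, its tank figures higher than mine, on the ground that tanks “hold G low, which favours first-order closure”.

The flasks gave 67.2 % in spring, 73.7 % at dusk and 53.1 % in winter, so the best was dusk.

    G → L (k = 2.50 min⁻¹)
    2 G → X (k = 3.40 M⁻¹ min⁻¹)
    G ⇌ E (K = 1.10, k = 0.530 min⁻¹)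
    G + X → Q (k = 1.60 M⁻¹ min⁻¹)
    G + L → D (k = 0.600 M⁻¹ min⁻¹)

At dusk the loss ratio came to 0.332, well above my 0.0545, although X there held 2.05 % of the charge against 32.1 % in winter. Put to use once more, for winter's flask charged with 2.6 M, the loss number gave a ratio of 3.46, hence 22.4 % of L, and that flask gave 24.2 %.

(The readings were generated by integration on assumed constants; noise was put on by code.)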